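**Strategy.** Each terminal ring (C1 butyryl-bearing, C2, C3 bridge-bearing, C4, C5 gem-dimethyl, C6) is disconnected at C4–C5 and C6–C1. The key step exploits that C4–C3–C2–C1 with the butyryl carbonyl has the carbon/oxygen pattern of a 3-substituted 4-alkoxy-6-propyl-2-pyranone, while C5–C6 is an isobutyrate. In one operation two isobutyrate enolates turn both pyranones into both carbocycles (four C–C bonds), with butyryl, bridge and oxygens already placed. The precursor is a tribenzylated butyrylphloroglucinol carrying two (4-benzyloxy-2-oxo-6-propylpyran-3-yl)methyl arms; all five masked oxygens are benzyl ethers, so one neutral hydrogenolysis finishes the synthesis.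

Key step: step 7

Remark: the target has no stereogenic centre or axis (achiral, drawn as one enol tautomer), so no stereocontrol is required; LDA is taken as the commercial solution.

**Step 1**
Reactants: 1 phloroglucinol; 2 butyryl chloride
Product: 3 1-(2,4,6-trihydroxyphenyl)butan-1-one
Conditions: AlCl3 (3.5 equiv), PhNO2–CH2Cl2, 0 °C → rt; aq. HCl
Reagents that add atoms: none
Why: Friedel–Crafts acylation of the very electron-rich triol should stop at the mono-ketone because the first acyl group, chelated to aluminium, deactivates the ring towards a second acylation.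

**Step 2**
Reactants: 3 1-(2,4,6-trihydroxyphenyl)butan-1-one
Product: 5 5-butanoyl-2,4,6-trihydroxybenzene-1,3-dicarbaldehyde, via bis(dimethyliminium) dichloride 4 (not isolated)
Conditions: POCl3 (3 equiv), DMF, EtOAc, 0 °C → rt; then H2O, 50 °C
Reagents that add atoms: N,N-dimethylformamide CN(C)C=O; water O
Why: Vilsmeier–Haack formylation should occur at the two remaining ring carbons, each still activated by three hydroxyl groups and far more nucleophilic than the ketone enol, and aqueous hydrolysis of the bis(iminium) salt releases the dialdehyde.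

**Step 3**
Reactants: 5 5-butanoyl-2,4,6-trihydroxybenzene-1,3-dicarbaldehyde
Product: 6 2,4,6-tris(benzyloxy)-5-butanoylbenzene-1,3-dicarbaldehyde
Conditions: BnBr (3.6 equiv), K2CO3, DMF, 60 °C
Reagents that add atoms: benzyl bromide BrCc1ccccc1
Why: Williamson etherification of the three acidic phenols should occur at oxygen because every ring carbon is already substituted and carbonate in a dipolar aprotic solvent gives free phenoxides, while the non-enolisable aldehydes and the weakly acidic ketone do not react with carbonate.

**Step 4**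
Reactants: 7 4-hydroxy-6-methyl-2H-pyran-2-one; 8 iodoethane
Product: 9 4-hydroxy-6-propyl-2H-pyran-2-one
Conditions: LDA (2.3 equiv), THF–DMPU, −78 °C; EtI (1.05 equiv), −78 → −20 °C; aq. HCl
Reagents that add atoms: none
Why: Alkylation of the pyranone dianion should take place at the 6-methyl carbon, the last-formed and most basic site, which is the established dianion γ-alkylation for extending the C6 side chain of this lactone.

**Step 5**
Reactants: 6 2,4,6-tris(benzyloxy)-5-butanoylbenzene-1,3-dicarbaldehyde; 9 4-hydroxy-6-propyl-2H-pyran-2-one (2.2 equiv)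
Product: 11 1-{2,4,6-tris(benzyloxy)-3,5-bis[(4-hydroxy-2-oxo-6-propyl-2H-pyran-3-yl)methyl]phenyl}butan-1-one, via bis(arylidene)pyrandione 10 (not isolated)
Conditions: Hantzsch ester (2.4 equiv), L-proline (20 mol %), CH2Cl2, rt → 40 °C
Reagents that add atoms: none
Why: Organocatalytic three-component reductive alkylation (Knoevenagel condensation at pyranone C3, then conjugate hydride transfer from the Hantzsch ester) should turn each formyl group into the CH2 bridge, the in situ reduction preventing addition of a second pyranone and leaving the hindered aryl ketone and the benzyl ethers untouched.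

**Step 6**
Reactants: 11 1-{2,4,6-tris(benzyloxy)-3,5-bis[(4-hydroxy-2-oxo-6-propyl-2H-pyran-3-yl)methyl]phenyl}butan-1-one
Product: 12 1-{2,4,6-tris(benzyloxy)-3,5-bis[(4-benzyloxy-2-oxo-6-propyl-2H-pyran-3-yl)methyl]phenyl}butan-1-one
Conditions: BnOH (2.6 equiv), PPh3, DIAD, THF, 0 °C → rt
Reagents that add atoms: benzyl alcohol OCc1ccccc1
Why: Mitsunobu etherification should benzylate the acidic 4-hydroxyl groups (pKa about 5) at oxygen, the mode known to give 4-alkoxy-2-pyranones rather than C3-alkylated or 2-alkoxy-4-pyranone isomers, under neutral conditions that everything else tolerates.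

**Step 7**
Reactants: 12 1-{2,4,6-tris(benzyloxy)-3,5-bis[(4-benzyloxy-2-oxo-6-propyl-2H-pyran-3-yl)methyl]phenyl}butan-1-one; 13 methyl isobutyrate (6.5 equiv)
Product: 15 1-{2,4,6-tris(benzyloxy)-3,5-bis[(2-benzyloxy-3-butanoyl-4-hydroxy-5,5-dimethyl-6-oxocyclohexa-1,3-dien-1-yl)methyl]phenyl}butan-1-one, via ring-opened bis(keto ester) enolate 14 (not isolated)
Conditions: 13, LDA (6 equiv), THF, −78 °C; add 12; −78 °C → rt; cold dilute HCl
Reagents that add atoms: none
Why: Proposed new method: the hard lithium enolate of 13 should add to the lactone carbonyl of each pyranone (future C4, forming C4–C5), the tetrahedral alkoxide should expel the ring oxygen as the enolate of the butyryl ketone, and the α-carbon of this enolate (future C1) should then be acylated by the tethered methyl ester (forming C6–C1) with loss of methoxide. The closest known reaction types are carbanion-induced ring transformations of 2-pyranones into carbocycles, alkoxide opening of 4-alkoxy-2-pyranones at the lactone carbonyl, and the Claisen (Dieckmann) cyclisation of 2,2-dimethyl-3,5-dioxo esters to cyclohexane-1,3,5-triones. Each of the two rings closes in a 6-exo-trig Dieckmann mode, helped by the gem-dimethyl group and by the cis relationship of enolate and ester inherited from the pyranone C3=C4 bond. No stereocentre is created, so no stereocontrol is needed. The step needs carbonyl addition rather than conjugate attack at the benzyloxy- or propyl-bearing ring carbons or deprotonation of the propyl α-CH2; a hard lithium enolate at −78 °C, the crowding at both conjugate positions (each attack would join two fully substituted carbons) and an excess of enolate are relied on, and immediate deprotonation of the acidic triketone (whose delocalised anion resists retro-Claisen attack by methoxide) should make the sequence irreversible. One further equivalent of enolate should convert the hindered central aryl ketone into its own enolate, which shields it from addition and is reprotonated on work-up.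

**Step 8**
Reactants: 15 1-{2,4,6-tris(benzyloxy)-3,5-bis[(2-benzyloxy-3-butanoyl-4-hydroxy-5,5-dimethyl-6-oxocyclohexa-1,3-dien-1-yl)methyl]phenyl}butan-1-one
Product: 16 target CNP0086314.0
Conditions: H2 (1 atm), 10% Pd/C, EtOAc, rt
Reagents that add atoms: none
Why: Catalytic hydrogenolysis should cleave the three aryl benzyl ethers and the two vinylogous benzyl esters under neutral conditions, while the tetrasubstituted, hydrogen-bonded enol–enone systems and the chelated aryl ketone resist reduction and no acid or base is present that could scramble the methylene bridges.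

**Compound list**

1 | phloroglucinol (benzene-1,3,5-triol) | Oc1cc(O)cc(O)c1 | starting material
2 | butyryl chloride | CCCC(Cl)=O | starting material
3 | 1-(2,4,6-trihydroxyphenyl)butan-1-one (butyrylphloroglucinol) | CCCC(=O)c1c(O)cc(O)cc1O | intermediate
4 | bis(N,N-dimethyliminium) dichloride of dialdehyde 5 (both formyl carbons as CH=NMe2+) | CCCC(=O)c1c(O)c(C=[N+](C)C)c(O)c(C=[N+](C)C)c1O.[Cl-].[Cl-] | intermediate (not isolated)
5 | 5-butanoyl-2,4,6-trihydroxybenzene-1,3-dicarbaldehyde | CCCC(=O)c1c(O)c(C=O)c(O)c(C=O)c1O | intermediate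
6 | 2,4,6-tris(benzyloxy)-5-butanoylbenzene-1,3-dicarbaldehyde | CCCC(=O)c1c(OCc2ccccc2)c(C=O)c(OCc2ccccc2)c(C=O)c1OCc1ccccc1 | intermediate
7 | 4-hydroxy-6-methyl-2H-pyran-2-one | CC1=CC(O)=CC(=O)O1 | starting material
8 | iodoethane | CCI | starting material
9 | 4-hydroxy-6-propyl-2H-pyran-2-one | CCCC1=CC(O)=CC(=O)O1 | intermediate
10 | bis-Knoevenagel adduct: 6 with each CHO condensed to a 3-arylidene-6-propylpyran-2,4-dione (alkene geometry undefined; drawn with both arms condensed, each arm being reduced as it forms) | CCCC(=O)c1c(OCc2ccccc2)c(C=C2C(=O)C=C(CCC)OC2=O)c(OCc2ccccc2)c(C=C2C(=O)C=C(CCC)OC2=O)c1OCc1ccccc1 | intermediate (not isolated)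
11 | 1-{2,4,6-tris(benzyloxy)-3,5-bis[(4-hydroxy-2-oxo-6-propyl-2H-pyran-3-yl)methyl]phenyl}butan-1-one | CCCC(=O)c1c(OCc2ccccc2)c(CC2=C(O)C=C(CCC)OC2=O)c(OCc2ccccc2)c(CC2=C(O)C=C(CCC)OC2=O)c1OCc1ccccc1 | intermediate
12 | 1-{2,4,6-tris(benzyloxy)-3,5-bis[(4-benzyloxy-2-oxo-6-propyl-2H-pyran-3-yl)methyl]phenyl}butan-1-one (key-step precursor) | CCCC(=O)c1c(OCc2ccccc2)c(CC2=C(OCc3ccccc3)C=C(CCC)OC2=O)c(OCc2ccccc2)c(CC2=C(OCc3ccccc3)C=C(CCC)OC2=O)c1OCc1ccccc1 | intermediate
13 | methyl isobutyrate | COC(=O)C(C)C | starting material
14 | ring-opened form of both arms: each arm ArCH2–C[C(=O)CMe2CO2Me]=C(OBn)–CH2C(=O)Pr, E at each alkene (ketone carbonyl and CH2C(=O)Pr cis, as inherited from the pyranone); drawn as the neutral keto form, present as its lithium enolates | CCCC(=O)c1c(OCc2ccccc2)c(C/C(C(=O)C(C)(C)C(=O)OC)=C(OCc2ccccc2)/CC(=O)CCC)c(OCc2ccccc2)c(C/C(C(=O)C(C)(C)C(=O)OC)=C(OCc2ccccc2)/CC(=O)CCC)c1OCc1ccccc1 | intermediate (not isolated)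
15 | 1-{2,4,6-tris(benzyloxy)-3,5-bis[(2-benzyloxy-3-butanoyl-4-hydroxy-5,5-dimethyl-6-oxocyclohexa-1,3-dien-1-yl)methyl]phenyl}butan-1-one (target as central tribenzyl ether and terminal C2 benzyl enol ethers) | CCCC(=O)C1=C(O)C(C)(C)C(=O)C(Cc2c(OCc3ccccc3)c(C(=O)CCC)c(OCc3ccccc3)c(CC3=C(OCc4ccccc4)C(C(=O)CCC)=C(O)C(C)(C)C3=O)c2OCc2ccccc2)=C1OCc1ccccc1 | intermediate
16 | CNP0086314.0: 1-{2,4,6-trihydroxy-3,5-bis[(3-butanoyl-2,4-dihydroxy-5,5-dimethyl-6-oxocyclohexa-1,3-dien-1-yl)methyl]phenyl}butan-1-one (one enol tautomer; achiral) | CCCC(=O)C1=C(O)C(Cc2c(O)c(CC3=C(O)C(C)(C)C(=O)C(C(=O)CCC)=C3O)c(O)c(C(=O)CCC)c2O)=C(O)C(C)(C)C1=O | target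

**Step count.** Total: 8 steps. Longest linear sequence: 7 steps (1, 2, 3, 5, 6, 7, 8); step 4 is the convergent branch.

**Steps most likely to fail**

Step 7 (riskiest, new method). The ester enolate may act as a base towards the propyl α-CH2 of the pyranone, or add in a conjugate sense, instead of adding to the lactone carbonyl. The stabilised ring-opened anion may also fail to close and be cleaved by methoxide in a retro-Claisen reaction. Transmetalation of the enolate to cerium would be the first remedy within the same approach. The fallback uses known chemistry, sets out from 3 and 6 and comes back at 16. Compound 3 is C,C-dimethylated (NaOMe, MeI, MeOH) with dearomatisation to butyrylfilicinic acid F1. Two equivalents are joined to dialdehyde 6 by the same Knoevenagel/Hantzsch ester reductive alkylation as in step 5, giving the central tribenzyl ether of the target F2. Hydrogenolysis (H2, Pd/C, EtOAc) then gives 16.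

Step 3. Etherification of the strongly chelated, weakly nucleophilic phenoxides may stay incomplete, or dearomatising C-benzylation may compete. The fallback forms the bridges on the free phenol and protects afterwards; it sets out from 3 and 9 and comes back at 12. Compound 9 is aminomethylated at C3 with Eschenmoser's salt to the Mannich base F3. Heating this with 3 in dioxane should expel dimethylamine, and the resulting 3-methylenepyrandione is trapped at the two free ring carbons of 3 to give the pentahydroxy bis-adduct F4. Exhaustive benzylation (BnBr, Cs2CO3, DMF) then gives 12, so that 5, 6 and 11 are bypassed.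

Step 5. Condensation at the doubly ortho-substituted aldehydes may be slow, or the arylidene may be captured by a second pyranone before hydride transfer. The fallback separates condensation and reduction; it sets out from 6 and 9 and comes back at 11. Condensation in the presence of thiophenol (piperidinium acetate, EtOH) traps each arylidene as the bis(α-phenylsulfanyl) adduct F5 (mixture of diastereomers, both stereocentres removed in the next operation). Radical desulfurisation (Bu3SnH, AIBN, toluene, 80 °C) then gives 11 without touching the benzyl ethers.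

**Further compounds**

F1 | step 7 | 2-butanoyl-3,5-dihydroxy-4,4-dimethylcyclohexa-2,5-dien-1-one (butyrylfilicinic acid) | CCCC(=O)C1=C(O)C=C(O)C(C)(C)C1=O
F2 | step 7 | central tribenzyl ether of the target | CCCC(=O)C1=C(O)C(Cc2c(OCc3ccccc3)c(CC3=C(O)C(C)(C)C(=O)C(C(=O)CCC)=C3O)c(OCc3ccccc3)c(C(=O)CCC)c2OCc2ccccc2)=C(O)C(C)(C)C1=O
F3 | step 3 | 3-[(dimethylamino)methyl]-4-hydroxy-6-propyl-2H-pyran-2-one | CCCC1=CC(O)=C(CN(C)C)C(=O)O1
F4 | step 3 | 1-{2,4,6-trihydroxy-3,5-bis[(4-hydroxy-2-oxo-6-propyl-2H-pyran-3-yl)methyl]phenyl}butan-1-one | CCCC(=O)c1c(O)c(CC2=C(O)C=C(CCC)OC2=O)c(O)c(CC2=C(O)C=C(CCC)OC2=O)c1O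
F5 | step 5 | 1-{2,4,6-tris(benzyloxy)-3,5-bis[(4-hydroxy-2-oxo-6-propyl-2H-pyran-3-yl)(phenylsulfanyl)methyl]phenyl}butan-1-one (diastereomer mixture) | CCCC(=O)c1c(OCc2ccccc2)c(C(Sc2ccccc2)C2=C(O)C=C(CCC)OC2=O)c(OCc2ccccc2)c(C(Sc2ccccc2)C2=C(O)C=C(CCC)OC2=O)c1OCc1ccccc1
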